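**Assumption:** (S)‑4‑(tert‑butyldimethylsilyloxy)cyclopent‑2‑en‑1‑one is taken as a commercial building block. Locants in each Why line follow the name of the compound under discussion.

## Retrosynthetic overview

1. Target 13 ⇐ p‑methoxyphenyl (PMP) ether 12 (CAN) ⇐ epoxy alcohol 11 (benzoate opening at the carbon remote from the carbinol) ⇐ cyclohexenone 10 (hydroxyl‑directed epoxidation).
2. Key disconnection: the six‑membered ring holds an α‑ketol, the C6 ketone beside the quaternary carbinol C1 (OH, CH2OBz). This lets the C1–C2 ring bond be shifted back onto C6, so 10 ⇐ 1‑(benzoyloxyacetyl)cyclopent‑2‑en‑1‑ol 9.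
3. 9 ⇐ enol ether 6 (dihydroxylation, benzoylation) ⇐ cis‑diol 5 (Mitsunobu inversion with 4‑methoxyphenol) ⇐ adduct 4 of 1‑ethoxyvinyllithium and enone 1.
4. Ring order: the cyclopentene is bought; the six‑membered carbocycle, the only ring of the target, arises from it by 5 → 6 ring expansion in step 6; the epoxide of steps 7–8 is transient.
5. Stereochemical relay: C4 of 1 → tertiary carbinol (step 1) → quaternary C1 (step 6) → epoxide face (step 7) → benzoate carbon (step 8).

Key step: step 6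

## Route

Step 1
Reactants: 1 (S)‑4‑(tert‑butyldimethylsilyloxy)cyclopent‑2‑en‑1‑one; 2 ethyl vinyl ether
Product: 4 (1R,4S)‑4‑(tert‑butyldimethylsilyloxy)‑1‑(1‑ethoxyethenyl)cyclopent‑2‑en‑1‑ol, via 1‑ethoxyvinyllithium 3 (not isolated)
Conditions: 2, t‑BuLi, THF, −78 → 0 °C; then 1, −78 °C; H2O
Reagents that add atoms: none
Why: 1,2‑Addition of an α‑alkoxyvinyllithium (acyl‑anion equivalent) to the enone carbonyl, the reagent entering anti to the C4 silyloxy group, so that the new tertiary hydroxyl should be cis to OTBS (1R).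

Step 2
Reactants: 4 (1R,4S)‑4‑(tert‑butyldimethylsilyloxy)‑1‑(1‑ethoxyethenyl)cyclopent‑2‑en‑1‑ol
Product: 5 (1R,4S)‑1‑(1‑ethoxyethenyl)cyclopent‑2‑ene‑1,4‑diol (cis‑diol)
Conditions: TBAF, THF, 0 °C
Reagents that add atoms: none
Why: Fluoride‑mediated Si–O cleavage, under which the acid‑labile enol ether and both stereocentres should stay unchanged.

Step 3
Reactants: 5 (1R,4S)‑1‑(1‑ethoxyethenyl)cyclopent‑2‑ene‑1,4‑diol
Product: 6 (1R,4R)‑1‑(1‑ethoxyethenyl)‑4‑(4‑methoxyphenoxy)cyclopent‑2‑en‑1‑ol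
Conditions: 4‑MeOC6H4OH, PPh3, DIAD, toluene, 0 °C → rt
Reagents that add atoms: 4‑methoxyphenol COc1ccc(O)cc1
Why: Mitsunobu etherification: the secondary allylic hydroxyl is activated as its oxyphosphonium ion and displaced by the phenoxide with SN2 inversion (4S → 4R) while the tertiary hydroxyl is inert, which places the aryloxy group trans to the tertiary hydroxyl and cis to the acyl equivalent, as the key step requires.

Step 4
Reactants: 6 (1R,4R)‑1‑(1‑ethoxyethenyl)‑4‑(4‑methoxyphenoxy)cyclopent‑2‑en‑1‑ol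
Product: 8 2‑hydroxy‑1‑[(1R,4R)‑1‑hydroxy‑4‑(4‑methoxyphenoxy)cyclopent‑2‑en‑1‑yl]ethan‑1‑one, via ethoxy hemiketal triol 7 (not isolated)
Conditions: OsO4 (2 mol %), NMO, acetone/H2O, 0 °C
Reagents that add atoms: N‑methylmorpholine N‑oxide C[N+]1([O-])CCOCC1; water O
Why: Catalytic OsO4/NMO dihydroxylation should take the electron‑rich enol ether in preference to the ring alkene, which is flanked by two oxygenated carbons, and the hemiketal collapses with loss of ethanol to the α,α′‑dihydroxy ketone, so no lasting stereocentre is formed.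

Step 5
Reactants: 8 2‑hydroxy‑1‑[(1R,4R)‑1‑hydroxy‑4‑(4‑methoxyphenoxy)cyclopent‑2‑en‑1‑yl]ethan‑1‑one
Product: 9 2‑[(1R,4R)‑1‑hydroxy‑4‑(4‑methoxyphenoxy)cyclopent‑2‑en‑1‑yl]‑2‑oxoethyl benzoate
Conditions: BzCl (1.05 equiv), 2,4,6‑collidine, CH2Cl2, −40 → 0 °C
Reagents that add atoms: benzoyl chloride O=C(Cl)c1ccccc1
Why: Acylation (nucleophilic acyl substitution) of the primary hydroxyl should be far faster than that of the tertiary α‑ketol hydroxyl, and the hindered base should not enolise the ketone; no stereocentre is touched.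

Step 6
Reactants: 9 2‑[(1R,4R)‑1‑hydroxy‑4‑(4‑methoxyphenoxy)cyclopent‑2‑en‑1‑yl]‑2‑oxoethyl benzoate
Product: 10 [(1R,4R)‑1‑hydroxy‑4‑(4‑methoxyphenoxy)‑6‑oxocyclohex‑2‑en‑1‑yl]methyl benzoate
Conditions: Zn(OTf)2 (20 mol %), 4 Å MS, (CH2Cl)2, 40 °C
Reagents that add atoms: none
Why: Zn(II) should bind the tertiary hydroxyl and the ketone oxygen of 9 in a five‑membered chelate with the two oxygens syn‑periplanar, and the alkenyl ring carbon C2 then shifts with its bonding pair from the carbinol carbon C1 to the exocyclic carbonyl carbon while the carbinol becomes the ring ketone (α‑ketol, or acyloin, rearrangement). The closest known reaction type is the Lewis‑acid‑promoted α‑ketol ring expansion of 1‑acylcycloalkanols, as in the D‑homoannulation of 17‑hydroxy‑20‑oxo steroids. The six‑membered ring is closed not by a cyclisation but by a suprafacial 1,2‑shift that inserts the acyl carbon between C1 and C2 of the cyclopentene, with relief of cyclopentene strain as the driving force. The one new stereocentre, the quaternary carbinol C1 of 10, is controlled by the carbinol stereocentre of 9 through the chelate: C2 bonds to the carbonyl face on which it lies, so the new hydroxyl stays on the face of the old one and CH2OBz takes the face of the old acyl group (1R, hydroxyl trans to the aryloxy group). The step needs migration of the sp2 carbon C2 in preference to the sp3 carbon C5 and a stop before a second ketol shift to the conjugated isomer. The first should be secured by the higher migratory aptitude of an alkenyl carbon, whose p orbital overlaps with the carbonyl π*, and the second by a mild catalytic Lewis acid at moderate temperature.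

Step 7
Reactants: 10 [(1R,4R)‑1‑hydroxy‑4‑(4‑methoxyphenoxy)‑6‑oxocyclohex‑2‑en‑1‑yl]methyl benzoate
Product: 11 [(1S,2S,5R,6S)‑2‑hydroxy‑5‑(4‑methoxyphenoxy)‑3‑oxo‑7‑oxabicyclo[4.1.0]heptan‑2‑yl]methyl benzoate
Conditions: VO(acac)2 (5 mol %), t‑BuOOH, CH2Cl2, 0 °C → rt
Reagents that add atoms: tert‑butyl hydroperoxide CC(C)(C)OO
Why: Vanadium‑catalysed hydroxyl‑directed epoxidation of an allylic alcohol: the vanadate ester of the tertiary hydroxyl delivers oxygen to the alkene face cis to that hydroxyl, which is also the face anti to CH2OBz and to the aryloxy group, so both epoxide stereocentres should be set by the quaternary carbon (whose descriptor changes from R to S only through CIP priorities).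

Step 8
Reactants: 11 [(1S,2S,5R,6S)‑2‑hydroxy‑5‑(4‑methoxyphenoxy)‑3‑oxo‑7‑oxabicyclo[4.1.0]heptan‑2‑yl]methyl benzoate
Product: 12 [(1S,2S,3S,4R)‑3‑(benzoyloxy)‑1,2‑dihydroxy‑4‑(4‑methoxyphenoxy)‑6‑oxocyclohexyl]methyl benzoate
Conditions: PhCO2H, Ti(OiPr)4, CH2Cl2, rt; aq. tartaric acid
Reagents that add atoms: benzoic acid OC(=O)c1ccccc1
Why: Titanium‑mediated opening of a 2,3‑epoxy alcohol by a carboxylic acid at the carbon remote from the carbinol: Ti(IV) bridges the tertiary alkoxide and the epoxide oxygen, and benzoate should attack C6 of 11 (next to C–OAr) with SN2 inversion rather than the neopentyl C1, which sets the benzoate cis to the aryloxy group and trans to the freed C2 hydroxyl.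

Step 9
Reactants: 12 [(1S,2S,3S,4R)‑3‑(benzoyloxy)‑1,2‑dihydroxy‑4‑(4‑methoxyphenoxy)‑6‑oxocyclohexyl]methyl benzoate
Product: 13 [(1S,2S,3R,4R)‑3‑(benzoyloxy)‑1,2,4‑trihydroxy‑6‑oxocyclohexyl]methyl benzoate (target)
Conditions: (NH4)2Ce(NO3)6, MeCN/H2O, 0 °C
Reagents that add atoms: none
Why: Oxidative cleavage of a p‑methoxyphenyl ether by cerium(IV) (aryl radical cation, attack of water at the ipso carbon, loss of benzoquinone) should free the C4 hydroxyl without touching the esters or any stereocentre; the C3 descriptor changes from S to R only through CIP priorities.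

## Compound list

1 | (S)‑4‑(tert‑butyldimethylsilyloxy)cyclopent‑2‑en‑1‑one | O=C1C=C[C@@H](O[Si](C)(C)C(C)(C)C)C1 | starting material
2 | ethyl vinyl ether | C=COCC | starting material
3 | 1‑ethoxyvinyllithium | [Li]C(=C)OCC | intermediate
4 | (1R,4S)‑4‑(tert‑butyldimethylsilyloxy)‑1‑(1‑ethoxyethenyl)cyclopent‑2‑en‑1‑ol | CCOC(=C)[C@]1(O)C=C[C@@H](O[Si](C)(C)C(C)(C)C)C1 | intermediate
5 | (1R,4S)‑1‑(1‑ethoxyethenyl)cyclopent‑2‑ene‑1,4‑diol | CCOC(=C)[C@]1(O)C=C[C@@H](O)C1 | intermediate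
6 | (1R,4R)‑1‑(1‑ethoxyethenyl)‑4‑(4‑methoxyphenoxy)cyclopent‑2‑en‑1‑ol | CCOC(=C)[C@]1(O)C=C[C@H](Oc2ccc(OC)cc2)C1 | intermediate
7 | 1‑ethoxy‑1‑[(1R,4R)‑1‑hydroxy‑4‑(4‑methoxyphenoxy)cyclopent‑2‑en‑1‑yl]ethane‑1,2‑diol (hemiketal, either configuration at the ketal carbon) | CCOC(O)(CO)[C@]1(O)C=C[C@H](Oc2ccc(OC)cc2)C1 | intermediate
8 | 2‑hydroxy‑1‑[(1R,4R)‑1‑hydroxy‑4‑(4‑methoxyphenoxy)cyclopent‑2‑en‑1‑yl]ethan‑1‑one | O=C(CO)[C@]1(O)C=C[C@H](Oc2ccc(OC)cc2)C1 | intermediate
9 | 2‑[(1R,4R)‑1‑hydroxy‑4‑(4‑methoxyphenoxy)cyclopent‑2‑en‑1‑yl]‑2‑oxoethyl benzoate | O=C(OCC(=O)[C@]1(O)C=C[C@H](Oc2ccc(OC)cc2)C1)c1ccccc1 | intermediate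
10 | [(1R,4R)‑1‑hydroxy‑4‑(4‑methoxyphenoxy)‑6‑oxocyclohex‑2‑en‑1‑yl]methyl benzoate | O=C(OC[C@@]1(O)C(=O)C[C@@H](Oc2ccc(OC)cc2)C=C1)c1ccccc1 | intermediate
11 | [(1S,2S,5R,6S)‑2‑hydroxy‑5‑(4‑methoxyphenoxy)‑3‑oxo‑7‑oxabicyclo[4.1.0]heptan‑2‑yl]methyl benzoate | O=C(OC[C@@]1(O)C(=O)C[C@@H](Oc3ccc(OC)cc3)[C@@H]2O[C@H]12)c1ccccc1 | intermediate
12 | [(1S,2S,3S,4R)‑3‑(benzoyloxy)‑1,2‑dihydroxy‑4‑(4‑methoxyphenoxy)‑6‑oxocyclohexyl]methyl benzoate | O=C(OC[C@@]1(O)C(=O)C[C@@H](Oc3ccc(OC)cc3)[C@@H](OC(=O)c2ccccc2)[C@@H]1O)c1ccccc1 | intermediate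
13 | [(1S,2S,3R,4R)‑3‑(benzoyloxy)‑1,2,4‑trihydroxy‑6‑oxocyclohexyl]methyl benzoate | O=C(OC[C@@]1(O)C(=O)C[C@@H](O)[C@@H](OC(=O)c2ccccc2)[C@@H]1O)c1ccccc1 | target

## Step count and risks

Total step count: 9. Longest linear sequence: 9.

Steps most likely to fail:

1. **Step 6 (ring expansion).** The chelated shift may be accompanied by migration of the saturated ring carbon, by a second ketol shift of the free product to the conjugated isomer, or by loss of facial control if an open transition state competes. Fallback, from 9: the tertiary hydroxyl would be capped as its trimethylsilyl ether, 2‑[(1R,4R)‑4‑(4‑methoxyphenoxy)‑1‑(trimethylsilyloxy)cyclopent‑2‑en‑1‑yl]‑2‑oxoethyl benzoate F1 (N‑trimethylsilylimidazole, CH2Cl2). The rearrangement would then be run as the aluminium‑promoted acyloin shift of an α‑silyloxy ketone (MAD or Me2AlCl, CH2Cl2, −78 °C), in which silicon passes from the old to the new oxygen through the same syn‑periplanar array. This gives [(1R,4R)‑4‑(4‑methoxyphenoxy)‑6‑oxo‑1‑(trimethylsilyloxy)cyclohex‑2‑en‑1‑yl]methyl benzoate F2, which is capped and cannot shift again. Dilute aqueous HCl in THF then returns to 10.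

2. **Step 8 (epoxide opening).** Benzoate may attack the wrong epoxide carbon, or the Lewis acid may isomerise the ketol. Fallback, from 10: dihydroxylation directed by the tertiary hydroxyl (OsO4·TMEDA, CH2Cl2, −78 °C) would give the all‑cis triol [(1S,2S,3R,4R)‑1,2,3‑trihydroxy‑4‑(4‑methoxyphenoxy)‑6‑oxocyclohexyl]methyl benzoate F3. Its secondary cis‑diol would be closed to the 2,3‑cyclic sulfate F4 (SO2Cl2, Et3N, −78 °C). SN2 opening with tetrabutylammonium benzoate in DMF should occur at the less hindered C3 with inversion, giving the C2 hydrogen sulfate of 12 F5. Acid hydrolysis (cat. H2SO4, THF/H2O) then returns to 12.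

3. **Step 3 (Mitsunobu etherification).** The weakly acidic phenol may couple sluggishly, and the allylic oxyphosphonium ion may suffer SN2′ transposition or elimination instead of clean inversion. Fallback, from 5: the secondary allylic alcohol would be oxidised (MnO2, CH2Cl2) to (R)‑4‑(1‑ethoxyethenyl)‑4‑hydroxycyclopent‑2‑en‑1‑one F6. Luche 1,2‑reduction (NaBH4, CeCl3, MeOH, −78 °C), with hydride entering anti to the larger 1‑ethoxyvinyl group, should give the trans‑diol (1R,4R)‑1‑(1‑ethoxyethenyl)cyclopent‑2‑ene‑1,4‑diol F7. Chan–Lam coupling of its secondary hydroxyl with (4‑methoxyphenyl)boronic acid (Cu(OAc)2, DMAP, O2, 4 Å MS), which proceeds with retention, returns to 6.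

## Further compounds

F1 | step 6 | 2‑[(1R,4R)‑4‑(4‑methoxyphenoxy)‑1‑(trimethylsilyloxy)cyclopent‑2‑en‑1‑yl]‑2‑oxoethyl benzoate | O=C(OCC(=O)[C@]1(O[Si](C)(C)C)C=C[C@H](Oc2ccc(OC)cc2)C1)c1ccccc1
F2 | step 6 | [(1R,4R)‑4‑(4‑methoxyphenoxy)‑6‑oxo‑1‑(trimethylsilyloxy)cyclohex‑2‑en‑1‑yl]methyl benzoate | O=C(OC[C@@]1(O[Si](C)(C)C)C(=O)C[C@@H](Oc2ccc(OC)cc2)C=C1)c1ccccc1
F3 | step 8 | [(1S,2S,3R,4R)‑1,2,3‑trihydroxy‑4‑(4‑methoxyphenoxy)‑6‑oxocyclohexyl]methyl benzoate | O=C(OC[C@@]1(O)C(=O)C[C@@H](Oc3ccc(OC)cc3)[C@H](O)[C@@H]1O)c1ccccc1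
F4 | step 8 | 2,3‑cyclic sulfate of triol F3 (sulfate bridging the C2 and C3 oxygens, cis to the C1 hydroxyl) | O=C(OC[C@@]1(O)C(=O)C[C@@H](Oc3ccc(OC)cc3)[C@@H]2OS(=O)(=O)O[C@H]12)c1ccccc1
F5 | step 8 | C2 hydrogen sulfate of 12 (12 with OSO3H in place of the C2 hydroxyl) | O=C(OC[C@@]1(O)C(=O)C[C@@H](Oc3ccc(OC)cc3)[C@@H](OC(=O)c2ccccc2)[C@@H]1OS(=O)(=O)O)c1ccccc1
F6 | step 3 | (R)‑4‑(1‑ethoxyethenyl)‑4‑hydroxycyclopent‑2‑en‑1‑one | CCOC(=C)[C@]1(O)C=CC(=O)C1
F7 | step 3 | (1R,4R)‑1‑(1‑ethoxyethenyl)cyclopent‑2‑ene‑1,4‑diol | CCOC(=C)[C@]1(O)C=C[C@H](O)C1
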